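**Retrosynthetic overview**

- The target is the C6–O veratroate of an all-cis oxolane, numbered O1, C2 (aryl), C3 (bearing exocyclic C6), C4 (OH), C5. Desilylation, acylation at the C6 oxygen and reduction of a C6 ester lead back to a methyl 4-silyloxy-2-aryloxolane-3-carboxylate.
- The strategy rests on one feature: C2 carries O1 and the aryl group while C3 carries the one-carbon unit C6, the imprint of O–H and CO added across an aryl alkyne. O1–C2 and C3–C6 are therefore cut together, through the C2=C3 dihydrofuran ester, back to ArC≡C–CH(OTBS)–CH2OH, CO and MeOH. This is the only ring-forming step.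
- C2 and C3 are set afterwards by syn hydrogenation of C2=C3 from the face away from the C4 silyl ether.
- C4 comes from D-glyceraldehyde acetonide (Ohira–Bestmann alkyne, Sonogashira coupling with 4-iodoveratrole, acetonide hydrolysis, bis-silylation, selective primary desilylation). The absolute configuration thus rests on the chiral pool and not on an enantioselective alkynylation of an enolisable α-oxy aldehyde.

Key step: step 6

Remark: (R)-2,2-dimethyl-1,3-dioxolane-4-carbaldehyde is taken as the commercial, configurationally defined source of C4 and is used freshly distilled because it oligomerises on storage. Ar = 3,4-dimethoxyphenyl.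

**Step 1**
Reactants: 1 (R)-2,2-dimethyl-1,3-dioxolane-4-carbaldehyde
Product: 2 (S)-4-ethynyl-2,2-dimethyl-1,3-dioxolane
Conditions: dimethyl (1-diazo-2-oxopropyl)phosphonate, K2CO3, MeOH, 0 °C to rt; product kept as a concentrated ethereal solution (volatile)
Reagents that add atoms: dimethyl (1-diazo-2-oxopropyl)phosphonate, COP(=O)(OC)C(=[N+]=[N-])C(C)=O
Why: Seyferth–Gilbert homologation in its Ohira–Bestmann form, in which methanolysis of the acetyl group frees the diazomethylphosphonate anion, this olefinates the aldehyde, and loss of N2 with 1,2-hydride shift gives the terminal alkyne under conditions mild enough to leave the α-stereocentre intact (the descriptor changes from R to S only through the CIP ranking).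

**Step 2**
Reactants: 2 (S)-4-ethynyl-2,2-dimethyl-1,3-dioxolane; 3 4-iodo-1,2-dimethoxybenzene
Product: 4 (4S)-4-[(3,4-dimethoxyphenyl)ethynyl]-2,2-dimethyl-1,3-dioxolane
Conditions: PdCl2(PPh3)2 (2 mol%), CuI (4 mol%), Et3N, THF, rt
Reagents that add atoms: none
Why: Sonogashira coupling of a terminal alkyne with an aryl iodide proceeds at room temperature and touches neither the acetonide nor the stereocentre.

**Step 3**
Reactants: 4 (4S)-4-[(3,4-dimethoxyphenyl)ethynyl]-2,2-dimethyl-1,3-dioxolane
Product: 5 (2S)-4-(3,4-dimethoxyphenyl)but-3-yne-1,2-diol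
Conditions: AcOH–H2O (4:1), 40 °C
Reagents that add atoms: none
Why: Acid-catalysed hydrolysis of the isopropylidene acetal in a medium too weak to ionise the propargylic C–O bond, so the configuration is kept.

**Step 4**
Reactants: 5 (2S)-4-(3,4-dimethoxyphenyl)but-3-yne-1,2-diol
Product: 6 (2S)-1,2-bis[(tert-butyldimethylsilyl)oxy]-4-(3,4-dimethoxyphenyl)but-3-yne
Conditions: TBSCl (2.5 equiv), imidazole (5 equiv), DMF, rt
Reagents that add atoms: tert-butyldimethylsilyl chloride, CC(C)(C)[Si](C)(C)Cl
Why: Standard imidazole-promoted silylation of both hydroxyls with excess silyl chloride.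

**Step 5**
Reactants: 6 (2S)-1,2-bis[(tert-butyldimethylsilyl)oxy]-4-(3,4-dimethoxyphenyl)but-3-yne
Product: 7 (2S)-2-[(tert-butyldimethylsilyl)oxy]-4-(3,4-dimethoxyphenyl)but-3-yn-1-ol
Conditions: HF·pyridine, pyridine, THF, 0 °C, stopped at full consumption of 6
Reagents that add atoms: none
Why: Selective desilylation on steric grounds, in which buffered HF·pyridine cleaves the unhindered primary TBS ether faster than the secondary one, while acidic fluoride conditions exclude silyl migration.

**Step 6**
Reactants: 7 (2S)-2-[(tert-butyldimethylsilyl)oxy]-4-(3,4-dimethoxyphenyl)but-3-yn-1-ol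
Product: 8 methyl (4S)-4-[(tert-butyldimethylsilyl)oxy]-2-(3,4-dimethoxyphenyl)-4,5-dihydrofuran-3-carboxylate
Conditions: PdCl2(MeCN)2 (5 mol%), p-benzoquinone (1.5 equiv), CO (1 atm), MeOH, −20 to 0 °C
Reagents that add atoms: carbon monoxide, [C-]#[O+]; methanol, CO
Why: Pd(II) binds the alkyne and the primary hydroxyl adds anti to palladium at the aryl-bearing carbon (O1–C2), the carbon best able to carry positive charge next to the electron-rich arene; the σ-vinylpalladium at C3 then inserts CO and the acylpalladium is cleaved by methanol (C3–C6), after which benzoquinone returns Pd(0) to Pd(II) and ends as hydroquinone. This is the Pd(II)-catalysed oxidative cyclisation–alkoxycarbonylation of alkynols that gives cyclic β-alkoxyacrylates, here in the 5-endo mode known from the carbonylative conversion of 3-yne-1,2-diols into furan-3-carboxylates. The oxolane ring closes 5-endo-dig, the alternative 4-exo attack at the propargylic alkyne carbon being strained and electronically mismatched. No stereocentre is created, and C4, which takes no part in the bond changes, keeps its S configuration. The step needs carbonylation to outrun protodepalladation of the vinylpalladium and needs the product not to lose silanol to the aromatic furan: methanol as solvent under CO favours fast insertion and methanolysis, the quinone takes up both protons so that acid never exceeds the catalyst loading, the C4 oxygen is silylated and not free, and the ester on C3 disfavours ionisation at C4 at 0 °C.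

**Step 7**
Reactants: 8 methyl (4S)-4-[(tert-butyldimethylsilyl)oxy]-2-(3,4-dimethoxyphenyl)-4,5-dihydrofuran-3-carboxylate
Product: 9 methyl (2S,3S,4S)-4-[(tert-butyldimethylsilyl)oxy]-2-(3,4-dimethoxyphenyl)oxolane-3-carboxylate
Conditions: H2 (5 bar), 10% Pd/C, EtOAc, rt, stopped at uptake of one equivalent
Reagents that add atoms: none
Why: Heterogeneous syn hydrogenation of the tetrasubstituted C2=C3 bond, in which the catalyst surface approaches the face opposite the bulky C4 silyloxy group so that both hydrogens arrive anti to it and aryl, ester and silyloxy groups end up mutually cis (C2 S, C3 S), with aprotic ethyl acetate chosen to hold back C–O hydrogenolysis and silyl loss.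

**Step 8**
Reactants: 9 methyl (2S,3S,4S)-4-[(tert-butyldimethylsilyl)oxy]-2-(3,4-dimethoxyphenyl)oxolane-3-carboxylate
Product: 10 {(2S,3S,4S)-4-[(tert-butyldimethylsilyl)oxy]-2-(3,4-dimethoxyphenyl)oxolan-3-yl}methanol
Conditions: DIBAL-H (3 equiv), CH2Cl2, −78 to −20 °C; aq. Rochelle salt
Reagents that add atoms: none
Why: DIBAL-H reduction of the ester to the primary alcohol at low temperature without base, so the epimerisable and elimination-prone C3 centre of the all-cis ester is never enolised.

**Step 9**
Reactants: 10 {(2S,3S,4S)-4-[(tert-butyldimethylsilyl)oxy]-2-(3,4-dimethoxyphenyl)oxolan-3-yl}methanol; 11 3,4-dimethoxybenzoyl chloride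
Product: 12 {(2S,3S,4S)-4-[(tert-butyldimethylsilyl)oxy]-2-(3,4-dimethoxyphenyl)oxolan-3-yl}methyl 3,4-dimethoxybenzoate
Conditions: Et3N, DMAP (cat.), CH2Cl2, 0 °C to rt
Reagents that add atoms: none
Why: DMAP-catalysed acylation of the only free hydroxyl with the acid chloride (nucleophilic catalysis of the Steglich type).

**Step 10**
Reactants: 12 {(2S,3S,4S)-4-[(tert-butyldimethylsilyl)oxy]-2-(3,4-dimethoxyphenyl)oxolan-3-yl}methyl 3,4-dimethoxybenzoate
Product: 13 [(2S,3R,4S)-2-(3,4-dimethoxyphenyl)-4-hydroxyoxolan-3-yl]methyl 3,4-dimethoxybenzoate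
Conditions: TBAF, AcOH (1:1), THF, 0 °C to rt
Reagents that add atoms: none
Why: Fluoride-induced desilylation buffered with acetic acid, which keeps the medium near neutral so that the primary ester does not migrate to the freed cis C4 hydroxyl and the electron-rich benzylic C2–O bond is not ionised (the C3 descriptor becomes R only through the CIP ranking).

**Compound list**

1 | (R)-2,2-dimethyl-1,3-dioxolane-4-carbaldehyde | O=C[C@H]1COC(C)(C)O1 | starting material
2 | (S)-4-ethynyl-2,2-dimethyl-1,3-dioxolane | C#C[C@H]1COC(C)(C)O1 | intermediate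
3 | 4-iodo-1,2-dimethoxybenzene | COc1ccc(I)cc1OC | starting material
4 | (4S)-4-[(3,4-dimethoxyphenyl)ethynyl]-2,2-dimethyl-1,3-dioxolane | COc1ccc(C#C[C@H]2COC(C)(C)O2)cc1OC | intermediate
5 | (2S)-4-(3,4-dimethoxyphenyl)but-3-yne-1,2-diol | COc1ccc(C#C[C@H](O)CO)cc1OC | intermediate
6 | (2S)-1,2-bis[(tert-butyldimethylsilyl)oxy]-4-(3,4-dimethoxyphenyl)but-3-yne | COc1ccc(C#C[C@H](O[Si](C)(C)C(C)(C)C)CO[Si](C)(C)C(C)(C)C)cc1OC | intermediate
7 | (2S)-2-[(tert-butyldimethylsilyl)oxy]-4-(3,4-dimethoxyphenyl)but-3-yn-1-ol | COc1ccc(C#C[C@H](O[Si](C)(C)C(C)(C)C)CO)cc1OC | intermediate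
8 | methyl (4S)-4-[(tert-butyldimethylsilyl)oxy]-2-(3,4-dimethoxyphenyl)-4,5-dihydrofuran-3-carboxylate | COC(=O)C1=C(c2ccc(OC)c(OC)c2)OC[C@H]1O[Si](C)(C)C(C)(C)C | intermediate
9 | methyl (2S,3S,4S)-4-[(tert-butyldimethylsilyl)oxy]-2-(3,4-dimethoxyphenyl)oxolane-3-carboxylate | COC(=O)[C@@H]1[C@H](O[Si](C)(C)C(C)(C)C)CO[C@@H]1c2ccc(OC)c(OC)c2 | intermediate
10 | {(2S,3S,4S)-4-[(tert-butyldimethylsilyl)oxy]-2-(3,4-dimethoxyphenyl)oxolan-3-yl}methanol | OC[C@@H]1[C@H](O[Si](C)(C)C(C)(C)C)CO[C@@H]1c2ccc(OC)c(OC)c2 | intermediate
11 | 3,4-dimethoxybenzoyl chloride | COc1ccc(C(=O)Cl)cc1OC | starting material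
12 | {(2S,3S,4S)-4-[(tert-butyldimethylsilyl)oxy]-2-(3,4-dimethoxyphenyl)oxolan-3-yl}methyl 3,4-dimethoxybenzoate | COc1ccc(C(=O)OC[C@@H]2[C@H](O[Si](C)(C)C(C)(C)C)CO[C@@H]2c3ccc(OC)c(OC)c3)cc1OC | intermediate
13 | [(2S,3R,4S)-2-(3,4-dimethoxyphenyl)-4-hydroxyoxolan-3-yl]methyl 3,4-dimethoxybenzoate | COc1ccc(C(=O)OC[C@@H]2[C@H](O)CO[C@@H]2c2ccc(OC)c(OC)c2)cc1OC | target

**Totals**

Total step count: 10. Longest linear sequence: 10 steps (1 to 13); 3 and 11 enter directly.

**Steps most likely to fail**

Step 6. The vinylpalladium may be protonated before it inserts CO, giving uncarbonylated cycloisomerisation. The acylpalladium may be captured by a second alkyne instead of methanol. Transient acid may strip the silyl group, after which the ring aromatises to the furan. The fallback sets out from 7 and separates ring closure from carbonylation. Iodoetherification (I2, NaHCO3, MeCN, 0 °C; 5-endo-dig, anti addition) should give tert-butyl{[(3R)-5-(3,4-dimethoxyphenyl)-4-iodo-2,3-dihydrofuran-3-yl]oxy}dimethylsilane F1, with the same spatial arrangement at the silyloxy carbon; the descriptor is R only because iodine raises the rank of the neighbouring carbon. Pd(0)-catalysed methoxycarbonylation of this vinyl iodide (Pd(OAc)2, dppf, CO 1 atm, MeOH, Et3N, DMF, 50 °C) should then give 8, where the route is rejoined.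

Step 7. The tetrasubstituted push–pull alkene may reduce sluggishly. Forcing it may bring hydrogenolysis of the allylic C4–O or, after reduction, the benzylic C2–O bond. Face selection by the silyl ether may also be incomplete. The fallback sets out from 8 and reduces the ester first. DIBAL-H (CH2Cl2, −78 °C) should give {(4S)-4-[(tert-butyldimethylsilyl)oxy]-2-(3,4-dimethoxyphenyl)-4,5-dihydrofuran-3-yl}methanol F2, an electron-rich enol ether to be handled base-washed and used at once. Homogeneous hydrogenation with [Ir(cod)(PCy3)(py)]PF6 (H2 1 atm, CH2Cl2, rt) follows; the primary hydroxyl binds iridium and brings the hindered alkene to the metal while the silyl ether still shields its own face. This should give 10 directly, where the route is rejoined.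

Step 5. Discrimination between the primary silyl ether and the rather exposed propargylic secondary one may be insufficient, leading to over-desilylation to the diol or to incomplete conversion. The fallback sets out from 5 and uses orthogonal protection instead of differential desilylation. Pivaloylation of the primary hydroxyl (PivCl, pyridine, CH2Cl2, −20 °C) should give (2S)-4-(3,4-dimethoxyphenyl)-2-hydroxybut-3-yn-1-yl 2,2-dimethylpropanoate F3. Silylation (TBSOTf, 2,6-lutidine, CH2Cl2, −78 °C) should give (2S)-2-[(tert-butyldimethylsilyl)oxy]-4-(3,4-dimethoxyphenyl)but-3-yn-1-yl 2,2-dimethylpropanoate F4. Reductive removal of the pivalate (DIBAL-H, CH2Cl2, −78 °C) should give 7, where the route is rejoined.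

**Further compounds**

F1 | step 6 | tert-butyl{[(3R)-5-(3,4-dimethoxyphenyl)-4-iodo-2,3-dihydrofuran-3-yl]oxy}dimethylsilane | COc1ccc(C2=C(I)[C@H](O[Si](C)(C)C(C)(C)C)CO2)cc1OC
F2 | step 7 | {(4S)-4-[(tert-butyldimethylsilyl)oxy]-2-(3,4-dimethoxyphenyl)-4,5-dihydrofuran-3-yl}methanol | COc1ccc(C2=C(CO)[C@H](O[Si](C)(C)C(C)(C)C)CO2)cc1OC
F3 | step 5 | (2S)-4-(3,4-dimethoxyphenyl)-2-hydroxybut-3-yn-1-yl 2,2-dimethylpropanoate | COc1ccc(C#C[C@H](O)COC(=O)C(C)(C)C)cc1OC
F4 | step 5 | (2S)-2-[(tert-butyldimethylsilyl)oxy]-4-(3,4-dimethoxyphenyl)but-3-yn-1-yl 2,2-dimethylpropanoate | COc1ccc(C#C[C@H](O[Si](C)(C)C(C)(C)C)COC(=O)C(C)(C)C)cc1OC
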